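The readings were generated by integration on assumed constants.

Two questions stand on this flask, and both turn on how many chains share out the X that has reacted, a count the earlier runs do not show.

| setting | dawn | spring | flask |
|---|---|---|---|
| X | 0.20 M | 0.13 M | 0.20 M |
| E | 2.5 mol% | 2.5 mol% | 2.5 mol% |
| remark | the very flask that is asked about, followed so far | run made earlier |  |
| time |  |  | 6.0 min |

- dawn (time / min: J / %, X / %): 0.167: 0.4, 99.4; 0.333: 0.2, 98.5; 0.667: 3.1, 97.0; 1.00: 7.0, 93.3; 1.33: 11.8, 88.2; 2.00: 23.7, 75.0; 2.50: 33.9, 66.0
- spring (time / min: J / %, X / %): 0.333: 0.2, 100.1; 1.00: 2.6, 96.7; 1.50: 6.8, 93.1; 2.50: 16.8, 83.1; 4.00: 36.9, 63.4; 5.00: 49.4, 49.5; 6.00: 60.4, 39.8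

(readings scatter by 0.5 percentage points)

* whether the average number of monomer units in a chain (chains begun, living or dead) reaches 100 by 6.0 min (yes / no)
* average number of monomer units in a chain (chains begun, living or dead) at 6.0 min

- the average divides the monomer in chains by the number of chains begun, living and dead together
- the analysis behind the earlier runs scatters by 0.5 percentage points, standard deviation
- the earlier runs do not show the number of chains; that part of a forecast is a guess

Let x be the fraction of X left and p the fraction reacted. In one extreme E begins its chains at the outset, so the first-order slope of X stands flat from the start and the length is p over the loading; but the slope of the dawn run, this flask so far, starts near zero. In the other extreme, slow initiation from an unspent E, chains are begun at a pace proportional to x and consume X at a pace proportional to chains times x. So x cancels, chains grow as √p, and so does the length, while p follows one curve with one clock τ: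

√p = tanh(t/τ), and early on τ = t/√(−ln x)

The dawn reading at 1.33 min gives τ = 3.75 min. The curve then puts x at 66.1 % at 2.50 min, where the reading is 66.0 %, so this curve, which spends no E, already holds the levelling of the slope, and we place the flask between the extremes, near this one.

At 6.0 min the curve gives p = 0.849, and the first extreme gives a length of 34.0. On this curve a length of 100 needs under 34.0 % of E begun by then, which, with chains growing as √p, is 21.5 % at 2.50 min. The dawn reading at that time shows no lag behind the curve, so we commit to yes, with the size of the length a guess.

The forecast gave no for the first question and 33 for the second, and its grounds read: "This suggests E is used up, or that chains are dying."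

    X + D → Q + J (k = 0.0110 M⁻¹ s⁻¹)
    E ⇌ D (K = 0.620, k = 0.310 s⁻¹)
    X + Q → J + Q, rate k3*[Q]*[X] (k = 10.0 M⁻¹ s⁻¹)

The flask answers yes, with a length of 213 at 6.0 min. Q stands at 7.95 × 10⁻⁴ M at 6.00 min, which is 15.9 % of the E charged, less than our 34.0 %. The clock's p of 0.849 leaves 15.1 % of X, and the flask holds 15 %. Taken inversely to the charge of X at the same loading of E, τ becomes 5.77 min for the spring run, which gives J 60.5 % at 6.00 min, where the reading is 60.4 %.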